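**Retrosynthetic overview**
- Target ⇒ (fluoride, same flask) its bis-silyl ether ⇒ key step: enantioselective photoredox ketyl–olefin coupling with radical–polar crossover between an A-ring salicylaldehyde and 4-silyloxystyrene. C3–C4 forms by radical addition, O1–C2 by cation capture, and both stereocentres arise here.
- A-ring aldehyde ⇒ chelation-controlled O-demethylation ⇒ silylation ⇒ ortho-formylation of 3,5-dimethoxy-4-prenylphenol.
- That phenol ⇒ Ir C–H borylation/oxidation of 2-prenyl-1,3-dimethoxybenzene ⇒ ortho-lithiation/prenylation of resorcinol dimethyl ether ⇒ resorcinol.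
- Styrene ⇒ Kumada vinylation of silyl-protected 4-bromophenol.
- Ring order: rings A and B are bought as benzenes; the pyran ring C is the only ring made, last, in the key step.

Compound numbers follow the forward sequence.
In step 8 the phosphoric acid enantiomer that induces the (4R) configuration is the one used; both enantiomers are commercial.

**Step 1**
Reactants: 1 resorcinol
Product: 2 1,3-dimethoxybenzene
Conditions: MeI (2.5 equiv), K2CO3, acetone, reflux
Reagents that add atoms: iodomethane CI
Why: Double Williamson ether synthesis (SN2 at MeI) gives the symmetric diether whose methoxy groups later serve as the directing pair, the C7 methoxy group and a temporary O1 mask.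

**Step 2**
Reactants: 2 1,3-dimethoxybenzene; 3 1-bromo-3-methylbut-2-ene (prenyl bromide)
Product: 5 1,3-dimethoxy-2-(3-methylbut-2-en-1-yl)benzene, via (2,6-dimethoxyphenyl)lithium 4 (not isolated)
Conditions: n-BuLi, THF, 0 °C → rt; then 3, CuI (5 mol%), −78 °C → rt
Reagents that add atoms: n-butyllithium [Li]CCCC (gives the Li of 4; no atom of it remains in 5)
Why: Directed ortho-metalation: the two methoxy groups direct lithiation to C2, and copper-assisted SN2 alkylation with the primary allylic bromide places the prenyl group between the two oxygens (future C8) without regioisomers.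

**Step 3**
Reactants: 5 1,3-dimethoxy-2-(3-methylbut-2-en-1-yl)benzene
Product: 7 3,5-dimethoxy-4-(3-methylbut-2-en-1-yl)phenol, via aryl pinacolboronate 6 (not isolated)
Conditions: [Ir(OMe)(cod)]2 (1.5 mol%), dtbpy (3 mol%), B2pin2 (0.7 equiv), THF, 80 °C; then NaBO3·4H2O, THF/H2O, rt
Reagents that add atoms: bis(pinacolato)diboron CC1(C)OB(OC1(C)C)B1OC(C)(C)C(C)(C)O1 (Bpin of 6); sodium perborate [Na+].[Na+].O[B-]1(O)OO[B-](O)(O)OO1 (phenol O of 7)
Why: Sterically governed iridium-catalysed aromatic C–H borylation takes the only ring C–H not ortho to a substituent (para to the prenyl group), and perborate oxidation of the C–B bond gives the phenol while leaving the trisubstituted alkene untouched.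

**Step 4**
Reactants: 7 3,5-dimethoxy-4-(3-methylbut-2-en-1-yl)phenol
Product: 8 6-hydroxy-2,4-dimethoxy-3-(3-methylbut-2-en-1-yl)benzaldehyde
Conditions: MgCl2, Et3N, (CH2O)n, MeCN, reflux
Reagents that add atoms: formaldehyde (as paraformaldehyde) C=O
Why: Casnati–Skattebøl ortho-formylation runs through the magnesium phenoxide exclusively ortho to the OH, and the two ortho positions of 7 are equivalent by symmetry, so a single aldehyde forms.

**Step 5**
Reactants: 8 6-hydroxy-2,4-dimethoxy-3-(3-methylbut-2-en-1-yl)benzaldehyde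
Product: 9 6-[(tert-butyldimethylsilyl)oxy]-2,4-dimethoxy-3-(3-methylbut-2-en-1-yl)benzaldehyde
Conditions: TBSCl, imidazole, DMF, rt
Reagents that add atoms: tert-butyldimethylsilyl chloride CC(C)(C)[Si](C)(C)Cl
Why: Silylation of the only free phenol masks the future C5–OH so that only the other ortho oxygen can close the pyran ring in step 8.

**Step 6**
Reactants: 9 6-[(tert-butyldimethylsilyl)oxy]-2,4-dimethoxy-3-(3-methylbut-2-en-1-yl)benzaldehyde
Product: 10 6-[(tert-butyldimethylsilyl)oxy]-2-hydroxy-4-methoxy-3-(3-methylbut-2-en-1-yl)benzaldehyde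
Conditions: MgI2·OEt2 (2 equiv), toluene/Et2O, 80 °C; aq NH4Cl work-up
Reagents that add atoms: none
Why: Chelation-controlled ether cleavage: Mg(II) bridges the formyl oxygen and the ortho OMe and iodide removes that methyl by SN2 (the para OMe cannot chelate and stays), under aprotic conditions that should spare the prenyl group and the aryl silyl ether.

**Step 7**
Reactants: 11 (4-bromophenoxy)(tert-butyl)dimethylsilane; 12 vinylmagnesium bromide
Product: 13 tert-butyl(4-ethenylphenoxy)dimethylsilane
Conditions: PdCl2(dppf) (2 mol%), THF, 50 °C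
Reagents that add atoms: none
Why: Kumada–Corriu cross-coupling (oxidative addition, transmetalation from vinyl-Mg, reductive elimination) gives the styrene; the aryl silyl ether is inert to the Grignard reagent.

**Step 8**
Reactants: 10 6-[(tert-butyldimethylsilyl)oxy]-2-hydroxy-4-methoxy-3-(3-methylbut-2-en-1-yl)benzaldehyde; 13 tert-butyl(4-ethenylphenoxy)dimethylsilane (2 equiv)
Product: 15 (2S,4R)-2-(4-hydroxyphenyl)-7-methoxy-8-(3-methylbut-2-en-1-yl)-3,4-dihydro-2H-chromene-4,5-diol, via bis-silyl flavan-4-ol 14 (not isolated)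
Conditions: fac-Ir(ppy)3 (1 mol%), TRIP (10 mol%, the enantiomer that furnishes (2S,4R)-14), CH2Cl2, 450 nm LEDs, −20 °C; then Et3N; then TBAF/AcOH (1:1), THF, 0 °C
Reagents that add atoms: none
Why: Proposed new method: excited fac-Ir(ppy)3 (E* ≈ −1.7 V vs SCE) reduces the formyl group of 10 by proton-coupled electron transfer through the chiral phosphoric acid; the phosphate-bound ketyl radical adds to the CH2 terminus of 13 (C3–C4 bond, enantio-determining, sets C4 as R); Ir(IV) (+0.77 V) oxidises the resulting p-silyloxybenzylic radical to the cation, which makes the cycle redox-neutral with no stoichiometric reductant; the free ortho OH then closes the ring (O1–C2) through a half-chair with the aryl group pseudo-equatorial and the C4–OH pushed pseudo-axial by peri strain with the 5-OTBS group, giving the 2,4-trans (2S) isomer; the closest known reaction types are enantioselective PCET ketyl (aza-pinacol) cyclisations with chiral phosphoric acids, intermolecular ketyl–styrene couplings, and radical–polar crossover capture of benzylic cations by O-nucleophiles; buffered fluoride finally removes both aryl silyl ethers without acid that would ionise the benzylic C4–OH.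

**Compound list**
1 | resorcinol | Oc1cccc(O)c1 | starting material
2 | 1,3-dimethoxybenzene | COc1cccc(OC)c1 | intermediate
3 | 1-bromo-3-methylbut-2-ene (prenyl bromide) | CC(C)=CCBr | starting material
4 | (2,6-dimethoxyphenyl)lithium | [Li]c1c(OC)cccc1OC | intermediate (not isolated)
5 | 1,3-dimethoxy-2-(3-methylbut-2-en-1-yl)benzene | COc1cccc(OC)c1CC=C(C)C | intermediate
6 | 2-[3,5-dimethoxy-4-(3-methylbut-2-en-1-yl)phenyl]-4,4,5,5-tetramethyl-1,3,2-dioxaborolane | COc1cc(cc(OC)c1CC=C(C)C)B1OC(C)(C)C(C)(C)O1 | intermediate (not isolated)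
7 | 3,5-dimethoxy-4-(3-methylbut-2-en-1-yl)phenol | COc1cc(O)cc(OC)c1CC=C(C)C | intermediate
8 | 6-hydroxy-2,4-dimethoxy-3-(3-methylbut-2-en-1-yl)benzaldehyde | COc1cc(O)c(C=O)c(OC)c1CC=C(C)C | intermediate
9 | 6-[(tert-butyldimethylsilyl)oxy]-2,4-dimethoxy-3-(3-methylbut-2-en-1-yl)benzaldehyde | COc1cc(O[Si](C)(C)C(C)(C)C)c(C=O)c(OC)c1CC=C(C)C | intermediate
10 | 6-[(tert-butyldimethylsilyl)oxy]-2-hydroxy-4-methoxy-3-(3-methylbut-2-en-1-yl)benzaldehyde | COc1cc(O[Si](C)(C)C(C)(C)C)c(C=O)c(O)c1CC=C(C)C | intermediate
11 | (4-bromophenoxy)(tert-butyl)dimethylsilane | CC(C)(C)[Si](C)(C)Oc1ccc(Br)cc1 | starting material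
12 | vinylmagnesium bromide | C=C[Mg]Br | starting material
13 | tert-butyl(4-ethenylphenoxy)dimethylsilane | C=Cc1ccc(O[Si](C)(C)C(C)(C)C)cc1 | intermediate
14 | (2S,4R)-5-[(tert-butyldimethylsilyl)oxy]-2-{4-[(tert-butyldimethylsilyl)oxy]phenyl}-7-methoxy-8-(3-methylbut-2-en-1-yl)-3,4-dihydro-2H-chromen-4-ol | COc1cc(O[Si](C)(C)C(C)(C)C)c2c(c1CC=C(C)C)O[C@H](c1ccc(O[Si](C)(C)C(C)(C)C)cc1)C[C@H]2O | intermediate (not isolated)
15 | (2S,4R)-2-(4-hydroxyphenyl)-7-methoxy-8-(3-methylbut-2-en-1-yl)-3,4-dihydro-2H-chromene-4,5-diol | COc1cc(O)c2c(c1CC=C(C)C)O[C@H](c1ccc(O)cc1)C[C@H]2O | target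

**Totals**
Total steps: 8. Longest linear sequence: 7 (steps 1–6, then 8).

**Steps most likely to fail, with fallbacks**

Step 8 (new enantioselective annulation; the acid may give low ee or ionise the very electron-rich benzylic alcohol). The fallback sets out from 10 and 13 and moves stereocontrol out of the radical step. The same photoredox annulation is run with achiral diphenyl phosphate (10 mol%), and the racemic 2,4-trans bis-silyl flavan-4-ol F1 is isolated. It is resolved by lipase-catalysed transesterification (Amano lipase PS, vinyl acetate, MTBE, 30 °C), which by Kazlauskas' rule acylates the (4R)-alcohol to the (2S,4R)-4-acetate F2, separable from the unreacted (2R,4S)-alcohol. K2CO3 in MeOH (0 °C → rt) then cleaves the acetate and both aryl silyl ethers, and the route is rejoined at 15.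

Step 3 (the prenyl alkene may be hydroborated or isomerised under iridium catalysis). The fallback sets out from 2 and introduces the oxygen before the alkene. Borylation/perborate oxidation of 2 gives, through 2-(3,5-dimethoxyphenyl)-4,4,5,5-tetramethyl-1,3,2-dioxaborolane F3, 3,5-dimethoxyphenol F4. TBSCl/imidazole gives tert-butyl(3,5-dimethoxyphenoxy)dimethylsilane F5. n-BuLi (THF, 0 °C) lithiates between the two methoxy groups to [4-(tert-butyldimethylsilyloxy)-2,6-dimethoxyphenyl]lithium F6, which is alkylated with 3 (CuI cat.) to tert-butyl[3,5-dimethoxy-4-(3-methylbut-2-en-1-yl)phenoxy]dimethylsilane F7. TBAF in THF then rejoins the route at 7.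

Step 6 (MgI2 may strip the silyl ether or be sluggish at the crowded methoxy group). The fallback sets out from 8 and swaps the basis of regiocontrol. BCl3 (CH2Cl2, −78 → −20 °C) removes only the methyl ortho to the formyl group through the boron chelate and gives 2,6-dihydroxy-4-methoxy-3-(3-methylbut-2-en-1-yl)benzaldehyde F8. The two phenols are then distinguished sterically: TBSCl (1.05 equiv), imidazole, CH2Cl2, −20 °C silylates the OH not flanked by the prenyl group, which rejoins the route at 10.

**Further compounds**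
F1 | step 8 | racemic (2S*,4R*)-5-[(tert-butyldimethylsilyl)oxy]-2-{4-[(tert-butyldimethylsilyl)oxy]phenyl}-7-methoxy-8-(3-methylbut-2-en-1-yl)-3,4-dihydro-2H-chromen-4-ol (1:1 mixture of enantiomers) | COc1cc(O[Si](C)(C)C(C)(C)C)c2c(c1CC=C(C)C)O[C@H](c1ccc(O[Si](C)(C)C(C)(C)C)cc1)C[C@H]2O.COc1cc(O[Si](C)(C)C(C)(C)C)c2c(c1CC=C(C)C)O[C@@H](c1ccc(O[Si](C)(C)C(C)(C)C)cc1)C[C@@H]2O
F2 | step 8 | (2S,4R)-5-[(tert-butyldimethylsilyl)oxy]-2-{4-[(tert-butyldimethylsilyl)oxy]phenyl}-7-methoxy-8-(3-methylbut-2-en-1-yl)-3,4-dihydro-2H-chromen-4-yl acetate | COc1cc(O[Si](C)(C)C(C)(C)C)c2c(c1CC=C(C)C)O[C@H](c1ccc(O[Si](C)(C)C(C)(C)C)cc1)C[C@H]2OC(C)=O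
F3 | step 3 | 2-(3,5-dimethoxyphenyl)-4,4,5,5-tetramethyl-1,3,2-dioxaborolane | COc1cc(OC)cc(c1)B1OC(C)(C)C(C)(C)O1
F4 | step 3 | 3,5-dimethoxyphenol | COc1cc(O)cc(OC)c1
F5 | step 3 | tert-butyl(3,5-dimethoxyphenoxy)dimethylsilane | COc1cc(OC)cc(O[Si](C)(C)C(C)(C)C)c1
F6 | step 3 | [4-(tert-butyldimethylsilyloxy)-2,6-dimethoxyphenyl]lithium | [Li]c1c(OC)cc(O[Si](C)(C)C(C)(C)C)cc1OC
F7 | step 3 | tert-butyl[3,5-dimethoxy-4-(3-methylbut-2-en-1-yl)phenoxy]dimethylsilane | COc1cc(O[Si](C)(C)C(C)(C)C)cc(OC)c1CC=C(C)C
F8 | step 6 | 2,6-dihydroxy-4-methoxy-3-(3-methylbut-2-en-1-yl)benzaldehyde | COc1cc(O)c(C=O)c(O)c1CC=C(C)C
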